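The 2,2,4,4-tetramethylcyclohexane-1,3,5-trione ring (ring B: C1 carries the benzylic carbon, C2 is the enol carbon, C3 and C5 are the C(CH3)2 carbons, C4 is the ketone between them, C6 the remaining ketone) alternates acyl carbons with carbanion-type carbons, like a cyclised methylated triketide. The key step uses this pattern: the isobutyryl unit C3–C4 is inserted between C2 and C5 by γ-acylation of the dianion of methyl 4-methyl-3-oxopentanoate with isobutyryl chloride and Dieckmann closure in the same flask. This forms C4–C5 and C2–C3 and gives syncarpic acid from two acyclic commercial compounds. Knoevenagel condensation and a catalytic enantioselective Friedel–Crafts-type Michael addition of the acylphloroglucinol complete the target.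

Key step: step 1

Remark on the chemistry: 5, 7 and 12 are enolised β-dicarbonyl compounds; each is written as a single tautomer, and the descriptor (S) of 12 refers to the enol tautomer written in the compound list.

The quinine- or quinidine-derived 9-epi squaramide 3-{[3,5-bis(trifluoromethyl)phenyl]amino}-4-[(6′-methoxycinchonan-9-yl)amino]cyclobut-3-ene-1,2-dione is used in step 4 as the pseudoenantiomer that delivers the arene to the Re face of the alkylidene carbon of 8, which corresponds to (S); one calibration run settles the choice.

Step 1
Reactants: 1 methyl 4-methyl-3-oxopentanoate; 2 2-methylpropanoyl chloride (isobutyryl chloride)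
Product: 5 syncarpic acid (2,2,4,4-tetramethylcyclohexane-1,3,5-trione), via dienediolate 3 (not isolated), via diketo ester enolate 4 (not isolated)
Conditions: NaH, THF, 0 °C; n-BuLi, 0 °C; 2, −78 to 0 °C; LiN(iPr)2, −78 to 50 °C; aq. HCl
Reagents that add atoms: none
Why: Double deprotonation of 1 (NaH at C2, n-BuLi at the C4 methine) gives dienediolate 3, whose tertiary γ-carbon is acylated by 2 to form the bond between the central ketone carbon and one C(CH3)2 carbon and to leave 4 as its β-keto ester enolate; LiN(iPr)2 then removes the only remaining acidic proton, the isopropyl methine, and this lithium enolate attacks the methyl ester carbon to form the second ring bond with loss of methoxide. The closest known reaction types are the γ-acylation of β-keto ester dianions with acid chlorides and the Dieckmann (intramolecular Claisen) condensation that closes cyclohexane-1,3-diones, as in the dimedone synthesis, where a ketone enolate closes onto an ester whose α-position is already deprotonated. The six-membered ring closes in the 6-(enolendo)-exo-trig mode, the only carbon-to-carbonyl closure open to 4 because every alternative aldol or Claisen ring would be four-membered. No stereocentre is formed. The step needs γ- over α- or O-acylation, which the higher charge density at the γ-carbon of 3 at −78 °C should secure, and C- over O-acylation in the ring closure, which the tight lithium enolate in THF should favour; the C-acylated product also leaves the equilibrium as the doubly stabilised enolate of 5, which shields it from retro-Claisen cleavage by methoxide.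

Step 2
Reactants: 5 syncarpic acid; 6 3-methylbutanal (isovaleraldehyde)
Product: 8 2,2,4,4-tetramethyl-6-(3-methylbutylidene)cyclohexane-1,3,5-trione, via Mannich base 7 (not isolated)
Conditions: piperidine (1.1 equiv), CH2Cl2, 0 °C to rt; then 1 M HCl, rt
Reagents that add atoms: none
Why: Knoevenagel condensation run in its Mannich/elimination form: the enol of 5 adds to the piperidinium ion of 6 to give Mannich base 7, which cannot accept a second molecule of 5, and protonation then expels piperidine by β-elimination to give the alkylidene trione, which has no E/Z isomers because the ring is symmetrical.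

Step 3
Reactants: 9 2-methylbenzene-1,3,5-triol; 10 3-phenylpropanoyl chloride
Product: 11 1-(2,4,6-trihydroxy-3-methylphenyl)-3-phenylpropan-1-one
Conditions: AlCl3 (3.5 equiv), PhNO2, 60 °C; then ice, aq. HCl
Reagents that add atoms: none
Why: Friedel–Crafts acylation of the very electron-rich triol, in which the two free ring positions of 9 are equivalent and the first acyl group, chelated to aluminium through its ortho phenols, deactivates the ring against a second acylation.

Step 4
Reactants: 8 2,2,4,4-tetramethyl-6-(3-methylbutylidene)cyclohexane-1,3,5-trione; 11 1-(2,4,6-trihydroxy-3-methylphenyl)-3-phenylpropan-1-one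
Product: 12 5-hydroxy-2,2,6,6-tetramethyl-4-[(1S)-3-methyl-1-[2,4,6-trihydroxy-3-methyl-5-(3-phenylpropanoyl)phenyl]butyl]cyclohex-4-ene-1,3-dione (target)
Conditions: quinine- or quinidine-derived squaramide organocatalyst (10 mol %, pseudoenantiomer chosen for the (S) adduct), CH2Cl2, −20 °C
Reagents that add atoms: none
Why: Friedel–Crafts-type Michael addition in which the squaramide N–H groups bind the 1,3-dicarbonyl unit of acceptor 8 and the quinuclidine nitrogen hydrogen-bonds a phenol of 11, so that the only unsubstituted carbon of ring A is delivered to the Re face of the alkylidene carbon, which sets the (S) centre under catalyst control, and the adduct is stabilised as the hydrogen-bonded enol.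

Compound list
1 | methyl 4-methyl-3-oxopentanoate | COC(=O)CC(=O)C(C)C | starting material
2 | 2-methylpropanoyl chloride (isobutyryl chloride) | CC(C)C(=O)Cl | starting material
3 | sodium lithium 1-methoxy-4-methylpenta-1,3-diene-1,3-diolate (dienediolate of 1) | COC([O-])=CC([O-])=C(C)C.[Na+].[Li+] | intermediate
4 | sodium enolate of methyl 4,4,6-trimethyl-3,5-dioxoheptanoate | COC(=O)C=C([O-])C(C)(C)C(=O)C(C)C.[Na+] | intermediate
5 | syncarpic acid (2,2,4,4-tetramethylcyclohexane-1,3,5-trione) | CC1(C)C(=O)CC(=O)C(C)(C)C1=O | intermediate
6 | 3-methylbutanal (isovaleraldehyde) | CC(C)CC=O | starting material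
7 | 5-hydroxy-2,2,6,6-tetramethyl-4-[3-methyl-1-(piperidin-1-yl)butyl]cyclohex-4-ene-1,3-dione (racemic Mannich base) | CC(C)CC(N1CCCCC1)C1=C(O)C(C)(C)C(=O)C(C)(C)C1=O | intermediate
8 | 2,2,4,4-tetramethyl-6-(3-methylbutylidene)cyclohexane-1,3,5-trione | CC(C)CC=C1C(=O)C(C)(C)C(=O)C(C)(C)C1=O | intermediate
9 | 2-methylbenzene-1,3,5-triol | Cc1c(O)cc(O)cc1O | starting material
10 | 3-phenylpropanoyl chloride | O=C(Cl)CCc1ccccc1 | starting material
11 | 1-(2,4,6-trihydroxy-3-methylphenyl)-3-phenylpropan-1-one | Cc1c(O)cc(O)c(C(=O)CCc2ccccc2)c1O | intermediate
12 | 5-hydroxy-2,2,6,6-tetramethyl-4-[(1S)-3-methyl-1-[2,4,6-trihydroxy-3-methyl-5-(3-phenylpropanoyl)phenyl]butyl]cyclohex-4-ene-1,3-dione | Cc1c(O)c(C(=O)CCc2ccccc2)c(O)c([C@H](CC(C)C)C2=C(O)C(C)(C)C(=O)C(C)(C)C2=O)c1O | target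

Total step count: 4. Longest linear sequence: 3 steps (steps 1, 2 and 4); step 3 is a one-step convergent branch.

Steps most likely to fail

Step 1. The ring closure may stall at the doubly deprotonated stage, because the ester carbonyl is deactivated by the neighbouring enolate, or it may divert to O-acylation and give an enol lactone. Fallback (sets out from 2, comes back at 5): the acyl terminus is activated as a thioester. Commercial S-tert-butyl ethanethioate, CC(=O)SC(C)(C)C, is deprotonated with LiN(SiMe3)2 (2 equiv) in THF at −78 °C and acylated with 2 in a crossed Claisen condensation to give S-tert-butyl 4-methyl-3-oxopentanethioate F1. Double deprotonation of F1 with LiN(iPr)2 and γ-acylation with a second portion of 2 should give S-tert-butyl 4,4,6-trimethyl-3,5-dioxoheptanethioate F2, which is not isolated. A third equivalent of LiN(iPr)2 should then close the ring with loss of 2-methylpropane-2-thiolate, a better leaving group on a more electrophilic carbonyl, in the manner of the thioester Claisen cyclisation of polyketide biosynthesis. Both ring bonds still arise in one flask, and acidic work-up should give 5.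

Step 4. Facial discrimination by the catalyst may be poor if an uncatalysed background addition competes, and enantiopurity may erode through reversible retro-Michael fragmentation of the adduct. Fallback (sets out from 8 and 11, comes back at 12): the addition is run without a chiral catalyst (catalytic Et3N, CH2Cl2, rt) to give the racemic adduct F3. Preparative chromatography on a chiral stationary phase (amylose tris(3,5-dimethylphenylcarbamate)) then separates 12 from its (R)-enantiomer F4, so that the stereocentre is secured by resolution instead of by asymmetric catalysis.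

Step 2. A second molecule of 5 may add to the newly formed alkylidene during the condensation, and the electron-poor alkene may oligomerise or hydrate on isolation. Fallback (sets out from 5 and 6, comes back at 8): the alkene is introduced only after the carbon–carbon bond is in place. Organocatalytic reductive alkylation (L-proline cat., diethyl 2,6-dimethyl-1,4-dihydropyridine-3,5-dicarboxylate, CH2Cl2, rt) reduces the alkylidene as it forms and should give 2,2,4,4-tetramethyl-6-(3-methylbutyl)cyclohexane-1,3,5-trione F5. Selenenylation at the doubly activated carbon (PhSeCl, pyridine, CH2Cl2, 0 °C) should give 2,2,4,4-tetramethyl-6-(3-methylbutyl)-6-(phenylselanyl)cyclohexane-1,3,5-trione F6. Oxidation with 3-chloroperbenzoic acid at −78 °C gives the selenoxide F7, whose syn-elimination on warming can only reach the side-chain CH2 hydrogens and so should return 8 in the absence of free 5.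

Further compounds
F1 | step 1 | S-tert-butyl 4-methyl-3-oxopentanethioate | CC(C)C(=O)CC(=O)SC(C)(C)C
F2 | step 1 | S-tert-butyl 4,4,6-trimethyl-3,5-dioxoheptanethioate | CC(C)C(=O)C(C)(C)C(=O)CC(=O)SC(C)(C)C
F3 | step 4 | racemic 5-hydroxy-2,2,6,6-tetramethyl-4-[3-methyl-1-[2,4,6-trihydroxy-3-methyl-5-(3-phenylpropanoyl)phenyl]butyl]cyclohex-4-ene-1,3-dione | Cc1c(O)c(C(=O)CCc2ccccc2)c(O)c(C(CC(C)C)C2=C(O)C(C)(C)C(=O)C(C)(C)C2=O)c1O
F4 | step 4 | (R)-enantiomer of 12 | Cc1c(O)c(C(=O)CCc2ccccc2)c(O)c([C@@H](CC(C)C)C2=C(O)C(C)(C)C(=O)C(C)(C)C2=O)c1O
F5 | step 2 | 2,2,4,4-tetramethyl-6-(3-methylbutyl)cyclohexane-1,3,5-trione | CC(C)CCC1C(=O)C(C)(C)C(=O)C(C)(C)C1=O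
F6 | step 2 | 2,2,4,4-tetramethyl-6-(3-methylbutyl)-6-(phenylselanyl)cyclohexane-1,3,5-trione | CC(C)CCC1([Se]c2ccccc2)C(=O)C(C)(C)C(=O)C(C)(C)C1=O
F7 | step 2 | 2,2,4,4-tetramethyl-6-(3-methylbutyl)-6-(phenylseleninyl)cyclohexane-1,3,5-trione | CC(C)CCC1([Se](=O)c2ccccc2)C(=O)C(C)(C)C(=O)C(C)(C)C1=O
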